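A neighbour flask charged with 0.60 M of solid substrate held coupling partner in surplus, so I asked which charge would be the limiting one in this flask.

solid substrate 1.5 M; coupling partner 1.05 M; time 12 h

    solid substrate ⇌ dissolved substrate, rate k1*(cs1 - [dissolved substrate]) while solid is left; crystals form when [dissolved substrate] > cs1 (cs1 = 0.57 M, k1 = 2.3 h⁻¹)
    dissolved substrate + coupling partner → target (k2 = 1.9 L mol⁻¹ h⁻¹)
    2 solid substrate → self-condensation product (k3 = 0.14 L mol⁻¹ h⁻¹)
    solid substrate + target → side product (k4 = 0.046 L mol⁻¹ h⁻¹)

- a species is counted by the solid substrate in it: one self-condensation product or side product counts as two
- for a step with 2 of a species take k times the square, and two of it per event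
- given per volume of solution although it is solid: solid substrate
- at the start none of the solid substrate is in solution
- run time (flask): 12 h

* how much target there is at 12 h, in percent of the solid substrate charged
* the change that raises the amount of target at 12 h, in percent of the solid substrate charged most ("none" if none brings more than 2 percentage points) (north-east / west / north-west / none)
* amount of target at 12 h, in percent of the solid substrate charged, after north-east

- north-east: doubling the solubility in step 1, all else as stated
- west: doubling the amount of coupling partner, all else as stated
- north-west: doubling the dissolution coefficient of step 1, all else as stated

1. Each target takes one coupling partner, so I set the upper bound at 70.0% of the charge.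

2. That left 30.0% of the charge as the spare, the share of substrate the flask can lose before coupling partner stops being the limiting reagent.

3. Dissolving into empty solution at 1.31 M h⁻¹ gave the solid a reckoned life of 1.14 h. Taking the solid to fall in a straight line over that life, I estimated the self-condensation loss at 16.0% of the charge.

4. With dissolved substrate held where dissolution matches step 2 at the charged partner, I reckoned a rate of 0.609 M h⁻¹. That gave a solid life of 2.46 h and an estimated loss of 34.5%. The spare lay between these two estimated losses.

5. For the lower end of the bracket, an estimate and not a strict bound, I subtracted the larger loss and a second-order tail of 2.92%, which gave 62.6%. I set side product aside, since target's half-life by step 4, 10 h, is longer than the reckoned solid life.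

6. West raises the upper bound itself, so I chose it.

The forecast gave 69%, 69.6% after north-east and west as best, holding that “The coupling partner is the limiting reagent”, and its figure fell inside my bracket.

The flask gave 68.9%, and 69.7% after north-east, and west gained 13 percentage points. Self-condensation product stood at 18.3% at 12.0 h, less than the spare. In the neighbour flask the spare was −75.0%, negative, so the charge of solid substrate became the upper bound. At the same two reckoned dissolving rates, my estimated loss goes with the square of the charge, giving 2.56% to 5.52%, and so an estimated target of 94.5% to 97.4%. That neighbour flask read 96.7% at 12.0 h, with 0% of its substrate and 45% of its coupling partner left.

The numbers stand for no real mixture; no experiment stands behind them.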